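## The problem

The target **19** is a flavonol, a 2-aryl-3-hydroxychromen-4-one. Its ring A is fully substituted: 5-OH, a 3-methylbut-2-enyl (prenyl) group at C6, 7-OMe and a second prenyl group at C8. Ring B carries 3'-OH and 4'-OMe. There is no stereocentre, so the task is one of regiochemistry and of telling five oxygen functions apart: 3-OH, 5-OH and 3'-OH stay free, O7 and O4' are methylated. Two aryl–CH2 bonds have to be made at C6 and C8 without touching ring B or C3. The prenyl groups next to phenols are the fragile part: acid can add a neighbouring OH across the double bond to give a chroman, and electrophilic oxidants epoxidise the trisubstituted alkenes. The C3 oxygen must therefore arrive by a method that spares such alkenes, and the last deprotection must be mild. The feature that opens the route is positional: C6 is ortho to both O5 and O7, and C8 is ortho to O7 and para to O5, so allyl groups placed on O5 and O7 can be handed to exactly these carbons by [3,3] shifts. Commercial diosmetin **1** already holds rings A, B and C with free 5-OH and 7-OH and the correct ring B pattern.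

## Retrosynthesis

**19 ⇒ 18.** The O–CH2 acetal bonds at O5 and O3' are cut, so the last step only releases two phenols from the bis(methoxymethyl) ether **18**. Methoxymethyl (MOM) is chosen because it survives carbonate alkylations, 200 °C in an amine solvent, the ruthenium carbene, NaH, LiN(i-Pr)2 and alkaline peroxide, and leaves in dilute methanolic acid. Benzyl ethers would need hydrogenolysis (reduces the prenyl groups) or boron halides (cyclise them), and silyl ethers would not last through the alkylations.

**18 ⇒ 15 ⇒ 14.** The C3–O bond is cut to give flavone **15**. Dioxirane epoxidation of the C2=C3 bond would also attack the prenyl groups, and an Algar–Flynn–Oyamada closure would mean rebuilding ring C from a chalcone. Deprotonation at C3, borylation and oxidation with nucleophilic peroxide leaves electron-rich alkenes alone. It tolerates no free OH, so the chelated 5-OH of **14** is first capped with chloromethyl methyl ether **4**. The oxidation is placed after the metathesis because ArCH2CH=C(CH3)2 is less prone to base-induced double-bond migration than ArCH2CH=CH2.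

**14 ⇒ 12.** The two terminal C=C bonds of the prenyl groups are cut, giving the 6,8-diallyl flavone **12** and 2-methylbut-2-ene **13**. A prenyl ether would put a 1,1-dimethylallyl group on the ortho carbon in a Claisen shift; an unsubstituted allyl group arrives with the same constitution by any path. The forward step is a twofold cross-metathesis that must leave the chromone C2=C3 bond alone.

**12 ⇒ 10.** The O7–CH3 bond is cut (iodomethane **11**). The rearrangement that makes **10** frees exactly the 7-OH that has to be methylated, and it is more acidic than the chelated 5-OH, so no extra protecting step is needed.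

**10 ⇒ 6 (key disconnection).** The C6–CH2 and C8–CH2 bonds are cut and both allyl groups are returned to O5 and O7, giving the bis(allyl) ether **6**. Direct electrophilic C-prenylation of a 5,7-dihydroxyflavone gives mixtures of C6, C8, O and bis products; halogenation followed by cross-coupling costs extra steps and brings linear/branched problems with prenyl metal reagents. **6** contains no C–C bond that **1** does not have. The forward reaction must move both groups; only C6 and C8 are free on ring A, and the expected path runs through **7**, **8** and **9**.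

**6 ⇒ 5 ⇒ 3 ⇒ 1.** Three O–C bonds are cut in the reverse order of phenol reactivity. The 7-OH of **1** is the most acidic and takes the first allyl group from allyl bromide **2** to give **3**. The 3'-OH is then capped with **4** to give **5**. The chelated 5-OH reacts last under forcing conditions with **2**.

## Roads not taken

**Alternative 1: Danheiser benzannulation for ring A.** The cut runs through ring A: 2-prenyl-3-(triisopropylsilyloxy)cyclobutenone A2 and the ynol ether 1-methoxy-5-methylhex-4-en-1-yne A3 are heated to give the mono-silylated diprenyl resorcinol A1.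
- Forward key step: 4π opening of A2 to a vinylketene, [2+2] addition to A3, a second 4π opening, 6π closure and tautomerisation.
- Merits: both prenyl groups, the methoxy group and two differentiated oxygens are placed with full regiocontrol at moderate temperature. No O-to-C migration and no metathesis are needed.
- Weak points: neither A2 nor A3 is commercial, and A3 is a volatile, labile ynol ether. The single free carbon of A1 must then be acylated between two oxygens with acid-sensitive prenyl groups present. Rings C and B are still to be built.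
- Comparison: this road is better in certainty of the substitution pattern, and a chalcone end game could bring the C3 oxygen with ring closure. It is clearly longer and rebuilds rings that **1** supplies. The chosen plan sets nine linear steps and only two new C–C bonds against it.

**Alternative 2: Thermal chromone annulation.** C4–C4a and O1–C2 are cut. The symmetric resorcinol 5-methoxy-4,6-diprenylbenzene-1,3-diol A5 and the α-pivaloyloxy aroylacetate A6 are heated in diphenyl ether at about 220–240 °C to give the 3,3'-dipivalate A4 of the target.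
- Forward key step: C-acylation of A5 at the carbon between its two hydroxyls, then cyclodehydration.
- Merits: this is the most convergent road. The C3 oxygen comes with A6, so no metalation is needed; the symmetry of A5 removes any regiochemical question; and the final ester cleavage is basic, which is gentler on prenyl groups than the acid step of the chosen plan.
- Weak points: two prenyl groups ortho to free phenols are held far above 200 °C, where closure to chromans and acyl transfer from the pivalates to the phenols are likely. Such condensations work best with phloroglucinol-type partners. Making A5 by double C-prenylation only moves the regiochemical problem.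
- Comparison: if the annulation worked it would be shorter and its end game cleaner. The chosen plan exposes only unsubstituted allyl groups to heat and borrows its regiocontrol from a preformed flavone.

**Alternative 3: Carbonylative alkyne annulation.** C4a–C4, C4–C3 and O1–C2 are cut. The iodoresorcinol A8, carbon monoxide A10 and the arylacetylene A9 are joined under PdCl2(PPh3)2 in diethylamine to give flavone A7, which is identical with **14**.
- Forward key step: oxidative addition of A8 to zerovalent palladium formed in the flask, insertion of A10, coupling with A9 to an ynone, and amine-mediated 6-endo closure.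
- Merits: modular and convergent at moderate temperature, with a symmetric aryl iodide, and it enters the chosen route three steps from the end.
- Weak points: it keeps the least secure end steps (5-O-protection, C3 oxidation, acid deprotection). Iodination on the way to A8 competes with iodoetherification of the prenyl alkenes. The iodide flanked by two hydroxyls is hindered, and 5-exo closure to aurones or carbonyl-free coupling to benzofurans can compete.
- Comparison: step count is similar or slightly higher, and modularity for analogues is a real advantage the chosen plan lacks. The chosen plan answers with fewer C–C bond formations and a key step well known on this ring system.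

Key step: step 4

Remark on the chemistry: in step 4 the 5-O-allyl group is assumed to migrate before the 7-O-allyl group, and intermediates **7**–**9** are numbered for that order; the other order leads to the same product **10**.

## Route

Step 1
Reactants: 1 diosmetin; 2 allyl bromide
Product: 3 7-(allyloxy)-5-hydroxy-2-(3-hydroxy-4-methoxyphenyl)chromen-4-one
Conditions: allyl bromide (1.05 equiv), K2CO3 (1.1 equiv), DMF, rt
Reagents that add atoms: allyl bromide, C=CCBr
Why: Williamson etherification; the 7-OH, a vinylogous acid para to the C4 carbonyl, is the most acidic hydroxyl and reacts first, while the guaiacol-type 3'-OH is less acidic and the chelated 5-OH is inert with limited base.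

Step 2
Reactants: 3 7-(allyloxy)-5-hydroxy-2-(3-hydroxy-4-methoxyphenyl)chromen-4-one; 4 chloromethyl methyl ether
Product: 5 7-(allyloxy)-5-hydroxy-2-[4-methoxy-3-(methoxymethoxy)phenyl]chromen-4-one
Conditions: MOMCl, i-Pr2NEt, DMF, 0 °C to rt
Reagents that add atoms: chloromethyl methyl ether, COCCl
Why: O-alkylation to the MOM acetal at the only non-chelated phenol; the 5-OH, hydrogen-bonded to C4=O, does not react with an amine base.

Step 3
Reactants: 5 7-(allyloxy)-5-hydroxy-2-[4-methoxy-3-(methoxymethoxy)phenyl]chromen-4-one; 2 allyl bromide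
Product: 6 5,7-bis(allyloxy)-2-[4-methoxy-3-(methoxymethoxy)phenyl]chromen-4-one
Conditions: allyl bromide (excess), K2CO3, DMF, 60 °C
Reagents that add atoms: allyl bromide, C=CCBr
Why: Forcing Williamson etherification of the chelated 5-OH, the usual way to 5-O-allyl and 5-O-prenyl flavone ethers; the MOM acetal is stable to base.

Step 4
Reactants: 6 5,7-bis(allyloxy)-2-[4-methoxy-3-(methoxymethoxy)phenyl]chromen-4-one
Product: 10 6,8-diallyl-5,7-dihydroxy-2-[4-methoxy-3-(methoxymethoxy)phenyl]chromen-4-one, via C6 ortho-dienone 7 (not isolated), via 6-allyl-7-allyloxy-5-hydroxyflavone 8 (not isolated), via C8 ortho-dienone 9 (not isolated)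
Conditions: N,N-diethylaniline (degassed), 200 °C, sealed tube, Ar
Reagents that add atoms: none
Why: Each aryl allyl ether undergoes a concerted, suprafacial [3,3] sigmatropic shift through a chair-like six-membered transition state; the closest known reaction type is the thermal aromatic Claisen rearrangement of 5- and 7-allyloxyflavones in N,N-diethylaniline. The 5-O-allyl group, twisted out of plane by the peri carbonyl, should move first to C6, its only free ortho carbon, giving dienone 7, which tautomerises to the chelated phenol 8. The 7-O-allyl group of 8 then finds C6 occupied and shifts to C8 through dienone 9, whose enolisation gives 10. Should the 7-O-allyl group reach C6 first, the 5-O-allyl group would arrive at C8 by an ortho shift onto the substituted C6 followed by a Cope shift, so both orders end in 10. No ring is closed and no stereocentre is created; the sp3 carbons of 7 and 9 are lost on enolisation. The selectivity needed is regiochemical only and the substrate secures it: C6 and C8 are the only unsubstituted ring A carbons, and an unsubstituted allyl group has the same constitution after a direct shift or a Claisen–Cope sequence. The basic solvent buffers the phenols formed and so holds back their addition to the new allyl groups; the aryl MOM ether and C3–H are inert.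

Step 5
Reactants: 10 6,8-diallyl-5,7-dihydroxy-2-[4-methoxy-3-(methoxymethoxy)phenyl]chromen-4-one; 11 iodomethane
Product: 12 6,8-diallyl-5-hydroxy-7-methoxy-2-[4-methoxy-3-(methoxymethoxy)phenyl]chromen-4-one
Conditions: MeI (1.2 equiv), K2CO3, acetone, rt to 40 °C
Reagents that add atoms: iodomethane, CI
Why: Williamson etherification; the 7-OH is the more acidic phenol, and the 5-OH, chelated to C4=O, stays free with limited MeI under mild conditions.

Step 6
Reactants: 12 6,8-diallyl-5-hydroxy-7-methoxy-2-[4-methoxy-3-(methoxymethoxy)phenyl]chromen-4-one; 13 2-methylbut-2-ene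
Product: 14 5-hydroxy-7-methoxy-2-[4-methoxy-3-(methoxymethoxy)phenyl]-6,8-bis(3-methylbut-2-enyl)chromen-4-one
Conditions: 2-methylbut-2-ene (large excess), second-generation Grubbs catalyst RuCl2(=CHPh)(H2IMes)(PCy3) (5–10 mol %), CH2Cl2, 40 °C, sealed vessel
Reagents that add atoms: 2-methylbut-2-ene, CC=C(C)C
Why: Olefin cross-metathesis exchanges each terminal CH2 for an isopropylidene group, a standard conversion of allylarenes and allylphenols into prenylarenes; the electron-poor trisubstituted chromone C2=C3 bond does not take part, and the new alkene has no E/Z issue.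

Step 7
Reactants: 14 5-hydroxy-7-methoxy-2-[4-methoxy-3-(methoxymethoxy)phenyl]-6,8-bis(3-methylbut-2-enyl)chromen-4-one; 4 chloromethyl methyl ether
Product: 15 7-methoxy-5-(methoxymethoxy)-2-[4-methoxy-3-(methoxymethoxy)phenyl]-6,8-bis(3-methylbut-2-enyl)chromen-4-one
Conditions: NaH, MOMCl, DMF, 0 °C to rt
Reagents that add atoms: chloromethyl methyl ether, COCCl
Why: Irreversible deprotonation with NaH breaks the chelate, and the hindered phenoxide is O-alkylated to the MOM acetal; a fully O-protected flavone is needed for the C3 metalation.

Step 8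
Reactants: 15 7-methoxy-5-(methoxymethoxy)-2-[4-methoxy-3-(methoxymethoxy)phenyl]-6,8-bis(3-methylbut-2-enyl)chromen-4-one
Product: 18 3-hydroxy-7-methoxy-5-(methoxymethoxy)-2-[4-methoxy-3-(methoxymethoxy)phenyl]-6,8-bis(3-methylbut-2-enyl)chromen-4-one, via 3-lithioflavone 16 (not isolated), via flavon-3-yl dimethyl boronate 17 (not isolated)
Conditions: LiN(i-Pr)2, THF, −78 °C; B(OMe)3, −78 to 0 °C; then 30% H2O2, aq NaOH, 0 °C
Reagents that add atoms: hydrogen peroxide, OO
Why: Carbonyl-directed deprotonation at C3, trapping as the boronate and oxidative 1,2-migration is the established flavone-to-flavonol conversion for O-protected flavones. Hydroperoxide anion is a nucleophilic oxidant and should leave the electron-rich prenyl alkenes alone; low temperature and a short metalation time limit deprotonation at the ArCH2 positions.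

Step 9
Reactants: 18 3-hydroxy-7-methoxy-5-(methoxymethoxy)-2-[4-methoxy-3-(methoxymethoxy)phenyl]-6,8-bis(3-methylbut-2-enyl)chromen-4-one
Product: 19 3,5-dihydroxy-2-(3-hydroxy-4-methoxyphenyl)-7-methoxy-6,8-bis(3-methylbut-2-enyl)chromen-4-one
Conditions: 3 M aq HCl, MeOH/THF, 40 °C, stopped at full conversion
Reagents that add atoms: none
Why: Acid-catalysed acetal exchange with methanol removes both MOM groups, the peri 5-O-MOM first; dilute methanolic acid at moderate temperature is the usual MOM removal on prenylated flavonoids and should be too mild to protonate the trisubstituted alkenes at a useful rate.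

## Compound list

1 | diosmetin, 5,7-dihydroxy-2-(3-hydroxy-4-methoxyphenyl)chromen-4-one | COc1ccc(-c2cc(=O)c3c(O)cc(O)cc3o2)cc1O | starting material
2 | allyl bromide | C=CCBr | starting material
3 | 7-(allyloxy)-5-hydroxy-2-(3-hydroxy-4-methoxyphenyl)chromen-4-one | COc1ccc(-c2cc(=O)c3c(O)cc(OCC=C)cc3o2)cc1O | intermediate
4 | chloromethyl methyl ether | COCCl | starting material
5 | 7-(allyloxy)-5-hydroxy-2-[4-methoxy-3-(methoxymethoxy)phenyl]chromen-4-one | COCOc1cc(-c2cc(=O)c3c(O)cc(OCC=C)cc3o2)ccc1OC | intermediate
6 | 5,7-bis(allyloxy)-2-[4-methoxy-3-(methoxymethoxy)phenyl]chromen-4-one | COCOc1cc(-c2cc(=O)c3c(OCC=C)cc(OCC=C)cc3o2)ccc1OC | intermediate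
7 | 6-allyl-7-(allyloxy)-2-[4-methoxy-3-(methoxymethoxy)phenyl]-6H-chromene-4,5-dione (C6 ortho-dienone, racemic at C6) | COCOc1cc(C2=CC(=O)C3=C(O2)C=C(OCC=C)C(CC=C)C3=O)ccc1OC | intermediate (not isolated)
8 | 6-allyl-7-(allyloxy)-5-hydroxy-2-[4-methoxy-3-(methoxymethoxy)phenyl]chromen-4-one | COCOc1cc(-c2cc(=O)c3c(O)c(CC=C)c(OCC=C)cc3o2)ccc1OC | intermediate (not isolated)
9 | 6,8-diallyl-5-hydroxy-2-[4-methoxy-3-(methoxymethoxy)phenyl]-8H-chromene-4,7-dione (C8 ortho-dienone, racemic at C8) | COCOc1cc(C2=CC(=O)C3=C(O2)C(CC=C)C(=O)C(CC=C)=C3O)ccc1OC | intermediate (not isolated)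
10 | 6,8-diallyl-5,7-dihydroxy-2-[4-methoxy-3-(methoxymethoxy)phenyl]chromen-4-one | COCOc1cc(-c2cc(=O)c3c(O)c(CC=C)c(O)c(CC=C)c3o2)ccc1OC | intermediate
11 | iodomethane | CI | starting material
12 | 6,8-diallyl-5-hydroxy-7-methoxy-2-[4-methoxy-3-(methoxymethoxy)phenyl]chromen-4-one | COCOc1cc(-c2cc(=O)c3c(O)c(CC=C)c(OC)c(CC=C)c3o2)ccc1OC | intermediate
13 | 2-methylbut-2-ene | CC=C(C)C | starting material
14 | 5-hydroxy-7-methoxy-2-[4-methoxy-3-(methoxymethoxy)phenyl]-6,8-bis(3-methylbut-2-enyl)chromen-4-one | COCOc1cc(-c2cc(=O)c3c(O)c(CC=C(C)C)c(OC)c(CC=C(C)C)c3o2)ccc1OC | intermediate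
15 | 7-methoxy-5-(methoxymethoxy)-2-[4-methoxy-3-(methoxymethoxy)phenyl]-6,8-bis(3-methylbut-2-enyl)chromen-4-one | COCOc1cc(-c2cc(=O)c3c(OCOC)c(CC=C(C)C)c(OC)c(CC=C(C)C)c3o2)ccc1OC | intermediate
16 | 3-lithio-7-methoxy-5-(methoxymethoxy)-2-[4-methoxy-3-(methoxymethoxy)phenyl]-6,8-bis(3-methylbut-2-enyl)chromen-4-one | COCOc1cc(-c2oc3c(CC=C(C)C)c(OC)c(CC=C(C)C)c(OCOC)c3c(=O)c2[Li])ccc1OC | intermediate (not isolated)
17 | dimethyl {7-methoxy-5-(methoxymethoxy)-2-[4-methoxy-3-(methoxymethoxy)phenyl]-6,8-bis(3-methylbut-2-enyl)-4-oxochromen-3-yl}boronate | COCOc1cc(-c2oc3c(CC=C(C)C)c(OC)c(CC=C(C)C)c(OCOC)c3c(=O)c2B(OC)OC)ccc1OC | intermediate (not isolated)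
18 | 3-hydroxy-7-methoxy-5-(methoxymethoxy)-2-[4-methoxy-3-(methoxymethoxy)phenyl]-6,8-bis(3-methylbut-2-enyl)chromen-4-one | COCOc1cc(-c2oc3c(CC=C(C)C)c(OC)c(CC=C(C)C)c(OCOC)c3c(=O)c2O)ccc1OC | intermediate
19 | 3,5-dihydroxy-2-(3-hydroxy-4-methoxyphenyl)-7-methoxy-6,8-bis(3-methylbut-2-enyl)chromen-4-one | COc1ccc(-c2oc3c(CC=C(C)C)c(OC)c(CC=C(C)C)c(O)c3c(=O)c2O)cc1O | target

## Step count and risk

Total step count: 9. Longest linear sequence: 9 steps, from **1** to **19**.

**Step 4 (key step).** The peri 5-O-allyl ether may be cleaved by heat instead of migrating, the second shift may stall, or a freshly formed phenol may add across its neighbouring allyl double bond. The fallback uses two single shifts and never makes a 5-O-allyl ether. It sets out from **5**: heating in N,N-diethylaniline moves the 7-O-allyl group onto ring A to give 8-allyl-5,7-dihydroxy-2-[4-methoxy-3-(methoxymethoxy)phenyl]chromen-4-one F1. The 7-OH is allylated again with **2** and K2CO3 in acetone to give 8-allyl-7-(allyloxy)-5-hydroxy-2-[4-methoxy-3-(methoxymethoxy)phenyl]chromen-4-one F2. A second heating sends that group to the remaining free ortho carbon, and the sequence comes back to the route at **10**. The regiochemistry of the first shift does not matter, because the second shift fills whichever of C6 and C8 is still free.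

**Step 8.** The amide base may deprotonate the doubly activated ArCH2 positions, C3 metalation next to the crowded peri substituent may be incomplete, or hydroperoxide may attack C2 of the chromone. The fallback moves the C3 oxidation ahead of the rearrangement, where no C-allyl or C-prenyl group exists. It sets out from **6**:
- the same metalation, borylation and oxidation gives 5,7-bis(allyloxy)-3-hydroxy-2-[4-methoxy-3-(methoxymethoxy)phenyl]chromen-4-one F3;
- **4** with i-Pr2NEt gives 5,7-bis(allyloxy)-3-(methoxymethoxy)-2-[4-methoxy-3-(methoxymethoxy)phenyl]chromen-4-one F4;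
- the twofold Claisen rearrangement as in step 4 gives 6,8-diallyl-5,7-dihydroxy-3-(methoxymethoxy)-2-[4-methoxy-3-(methoxymethoxy)phenyl]chromen-4-one F5;
- methylation with **11** as in step 5 gives 6,8-diallyl-5-hydroxy-7-methoxy-3-(methoxymethoxy)-2-[4-methoxy-3-(methoxymethoxy)phenyl]chromen-4-one F6;
- cross-metathesis with **13** as in step 6 gives 5-hydroxy-7-methoxy-3-(methoxymethoxy)-2-[4-methoxy-3-(methoxymethoxy)phenyl]-6,8-bis(3-methylbut-2-enyl)chromen-4-one F7;
- HCl in methanol removes both MOM groups, and the sequence comes back to the route at **19**.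

**Step 6.** The reaction may stall after one metathesis, the double bond may migrate into conjugation with the ring through Ru–H species from catalyst decay, or the allyl groups may homodimerise. The fallback builds the prenyl termini by carbonyl olefination instead. It sets out from **12**: NaH and **4** give 6,8-diallyl-7-methoxy-5-(methoxymethoxy)-2-[4-methoxy-3-(methoxymethoxy)phenyl]chromen-4-one F8. Lemieux–Johnson cleavage (catalytic OsO4, NaIO4, 2,6-lutidine, dioxane–water) gives 2,2'-{7-methoxy-5-(methoxymethoxy)-2-[4-methoxy-3-(methoxymethoxy)phenyl]-4-oxochromene-6,8-diyl}diacetaldehyde F9. A twofold Wittig reaction with Ph3P=C(CH3)2 (from isopropyltriphenylphosphonium iodide and n-BuLi, THF, −78 °C to rt) comes back to the route at **15**.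

**Step 9.** Once the 5-O-MOM group has fallen off, the 5-OH may add across the C6 prenyl double bond under acid, or methanol may add to the trisubstituted alkenes, before the slower 3'-O-MOM is gone. The fallback runs the acid step while the side chains are still allyl groups, which cannot form a stabilised tertiary cation, and makes the prenyl groups last. It sets out from **12**: the 5-O-MOM ether F8 is made as described above. Metalation, borylation and oxidation as in step 8 (kept at −78 °C to avoid allyl-to-propenyl migration) give 6,8-diallyl-3-hydroxy-7-methoxy-5-(methoxymethoxy)-2-[4-methoxy-3-(methoxymethoxy)phenyl]chromen-4-one F10. HCl in methanol gives 6,8-diallyl-3,5-dihydroxy-2-(3-hydroxy-4-methoxyphenyl)-7-methoxychromen-4-one F11. Cross-metathesis with **13** and the second-generation Grubbs catalyst RuCl2(=CHPh)(H2IMes)(PCy3) comes back to the route at **19**.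

**Step 1.** Alkylation may not stop at O7 and may spread to the 3'-OH. The fallback makes the difference between the oxygens one of ester lability. It sets out from **1**: Ac2O in pyridine gives diosmetin 5,7,3'-triacetate F12. Alkylative replacement of the most labile 7-acetate (**2**, K2CO3, KI, acetone, reflux) gives 7-(allyloxy)-2-(3-acetoxy-4-methoxyphenyl)-4-oxochromen-5-yl acetate F13. Methanolysis (K2CO3, MeOH) comes back to the route at **3**.

## Further compounds

F1 | step 4 | 8-allyl-5,7-dihydroxy-2-[4-methoxy-3-(methoxymethoxy)phenyl]chromen-4-one | COCOc1cc(-c2cc(=O)c3c(O)cc(O)c(CC=C)c3o2)ccc1OC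
F2 | step 4 | 8-allyl-7-(allyloxy)-5-hydroxy-2-[4-methoxy-3-(methoxymethoxy)phenyl]chromen-4-one | COCOc1cc(-c2cc(=O)c3c(O)cc(OCC=C)c(CC=C)c3o2)ccc1OC
F3 | step 8 | 5,7-bis(allyloxy)-3-hydroxy-2-[4-methoxy-3-(methoxymethoxy)phenyl]chromen-4-one | COCOc1cc(-c2oc3cc(OCC=C)cc(OCC=C)c3c(=O)c2O)ccc1OC
F4 | step 8 | 5,7-bis(allyloxy)-3-(methoxymethoxy)-2-[4-methoxy-3-(methoxymethoxy)phenyl]chromen-4-one | COCOc1cc(-c2oc3cc(OCC=C)cc(OCC=C)c3c(=O)c2OCOC)ccc1OC
F5 | step 8 | 6,8-diallyl-5,7-dihydroxy-3-(methoxymethoxy)-2-[4-methoxy-3-(methoxymethoxy)phenyl]chromen-4-one | COCOc1cc(-c2oc3c(CC=C)c(O)c(CC=C)c(O)c3c(=O)c2OCOC)ccc1OC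
F6 | step 8 | 6,8-diallyl-5-hydroxy-7-methoxy-3-(methoxymethoxy)-2-[4-methoxy-3-(methoxymethoxy)phenyl]chromen-4-one | COCOc1cc(-c2oc3c(CC=C)c(OC)c(CC=C)c(O)c3c(=O)c2OCOC)ccc1OC
F7 | step 8 | 5-hydroxy-7-methoxy-3-(methoxymethoxy)-2-[4-methoxy-3-(methoxymethoxy)phenyl]-6,8-bis(3-methylbut-2-enyl)chromen-4-one | COCOc1cc(-c2oc3c(CC=C(C)C)c(OC)c(CC=C(C)C)c(O)c3c(=O)c2OCOC)ccc1OC
F8 | step 6 | 6,8-diallyl-7-methoxy-5-(methoxymethoxy)-2-[4-methoxy-3-(methoxymethoxy)phenyl]chromen-4-one | COCOc1cc(-c2cc(=O)c3c(OCOC)c(CC=C)c(OC)c(CC=C)c3o2)ccc1OC
F9 | step 6 | 2,2'-{7-methoxy-5-(methoxymethoxy)-2-[4-methoxy-3-(methoxymethoxy)phenyl]-4-oxochromene-6,8-diyl}diacetaldehyde | COCOc1cc(-c2cc(=O)c3c(OCOC)c(CC=O)c(OC)c(CC=O)c3o2)ccc1OC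
F10 | step 9 | 6,8-diallyl-3-hydroxy-7-methoxy-5-(methoxymethoxy)-2-[4-methoxy-3-(methoxymethoxy)phenyl]chromen-4-one | COCOc1cc(-c2oc3c(CC=C)c(OC)c(CC=C)c(OCOC)c3c(=O)c2O)ccc1OC
F11 | step 9 | 6,8-diallyl-3,5-dihydroxy-2-(3-hydroxy-4-methoxyphenyl)-7-methoxychromen-4-one | COc1ccc(-c2oc3c(CC=C)c(OC)c(CC=C)c(O)c3c(=O)c2O)cc1O
F12 | step 1 | diosmetin 5,7,3'-triacetate, 2-(3-acetoxy-4-methoxyphenyl)-4-oxochromene-5,7-diyl diacetate | COc1ccc(-c2cc(=O)c3c(OC(C)=O)cc(OC(C)=O)cc3o2)cc1OC(C)=O
F13 | step 1 | 7-(allyloxy)-2-(3-acetoxy-4-methoxyphenyl)-4-oxochromen-5-yl acetate | COc1ccc(-c2cc(=O)c3c(OC(C)=O)cc(OCC=C)cc3o2)cc1OC(C)=O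
A1 | alternative 1 | 3-methoxy-2,4-bis(3-methylbut-2-enyl)-5-(triisopropylsilyloxy)phenol | COc1c(CC=C(C)C)c(O)cc(O[Si](C(C)C)(C(C)C)C(C)C)c1CC=C(C)C
A2 | alternative 1 | 2-(3-methylbut-2-enyl)-3-(triisopropylsilyloxy)cyclobut-2-en-1-one | CC(C)=CCC1=C(O[Si](C(C)C)(C(C)C)C(C)C)CC1=O
A3 | alternative 1 | 1-methoxy-5-methylhex-4-en-1-yne | COC#CCC=C(C)C
A4 | alternative 2 | 3,3'-di-O-pivaloyl derivative of the target | COc1ccc(-c2oc3c(CC=C(C)C)c(OC)c(CC=C(C)C)c(O)c3c(=O)c2OC(=O)C(C)(C)C)cc1OC(=O)C(C)(C)C
A5 | alternative 2 | 5-methoxy-4,6-bis(3-methylbut-2-enyl)benzene-1,3-diol | COc1c(CC=C(C)C)c(O)cc(O)c1CC=C(C)C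
A6 | alternative 2 | methyl 3-[4-methoxy-3-(pivaloyloxy)phenyl]-3-oxo-2-(pivaloyloxy)propanoate (racemic) | COC(=O)C(OC(=O)C(C)(C)C)C(=O)c1ccc(OC)c(OC(=O)C(C)(C)C)c1
A7 | alternative 3 | 5-hydroxy-7-methoxy-2-[4-methoxy-3-(methoxymethoxy)phenyl]-6,8-bis(3-methylbut-2-enyl)chromen-4-one (identical with 14) | COCOc1cc(-c2cc(=O)c3c(O)c(CC=C(C)C)c(OC)c(CC=C(C)C)c3o2)ccc1OC
A8 | alternative 3 | 2-iodo-5-methoxy-4,6-bis(3-methylbut-2-enyl)benzene-1,3-diol | COc1c(CC=C(C)C)c(O)c(I)c(O)c1CC=C(C)C
A9 | alternative 3 | 4-ethynyl-1-methoxy-2-(methoxymethoxy)benzene | C#Cc1ccc(OC)c(OCOC)c1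
A10 | alternative 3 | carbon monoxide | [C-]#[O+]
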